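**Plan**
- Retrosynthesis: remove the C9 angelate, the C11=C13 methylene and the C9 carbinol to reach a Z-cyclodecenone lactone; re-join C4 to C9; cut the resulting decalin into a methoxy toluquinone (ring A, C15) and a 1-benzyloxy-3-alkyl diene (C5–C8, C11, C12).
- Enabling feature: C4 and C9 face each other across the ten-membered ring, five ring bonds apart on either side. A C4–C9 bond therefore gives a cis-decalin (ring A: C4, C3, C2, C1, C10, C9; ring B: C4–C9) in which the C9 oxygen and the Z C4=C5 bond are the two ends of a Grob fragmentation.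
- Forward order: Diels–Alder builds ring B on ring A; ring A is adjusted (C9–OH, C10 methyl carbinol, C3–OH); the γ-lactone is closed on ring B; fragmentation opens both six-membered rings to the ten-membered ring; C9 reduction, α-methylenation, angeloylation and desilylation finish.
- Stereochemistry: endo cycloaddition sets C4/C5; the C5 ether steers angular hydroxylation to the cis fusion; chelated methyl addition sets C10; equatorial hydride delivery sets C3; syn hydroboration on the convex face sets C6/C7; lipase resolution gives the absolute configuration; the cis fusion with equatorial mesylate gives the Z alkene; dipole-controlled reduction sets C9; the ester geometry comes from angelic acid.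

Key step: step 16

Remarks on the chemistry:
- Germacrane numbering of the target is used for all intermediates (C14 on C10, C15 on C4; side chain C11, C12, C13). In the decalins β is the face of the C4 methyl group and α the opposite face.
- Racemic intermediates are drawn as the enantiomer that is carried on.
- Assumption: the lipase follows the Kazlauskas rule with the C4 side as the large group, so the (3R)-alcohol is acetylated and the wanted (3S)-alcohol remains.

**Route**

Step 1
Reactants: 1 2-methoxy-6-methylphenol
Product: 2 2-methoxy-6-methyl-1,4-benzoquinone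
Conditions: O2 (1 atm), Co(salen) (5 mol %), DMF, rt
Reagents that add atoms: dioxygen, O=O
Why: Co(salen)-catalysed aerobic oxidation of a 2,6-disubstituted phenol with a free para position should give the para-quinone (phenol-to-quinone oxidation).

Step 2
Reactants: 3 but-3-yn-1-ol
Product: 4 benzyl but-3-yn-1-yl ether
Conditions: NaH, BnBr, Bu4NI (cat.), THF, 0 °C to rt
Reagents that add atoms: benzyl bromide, BrCc1ccccc1
Why: Williamson ether synthesis, in which O-alkylation of the alkoxide is much faster than deprotonation of the alkyne C–H by NaH.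

Step 3
Reactants: 4 benzyl but-3-yn-1-yl ether; 5 benzyl vinyl ether
Product: 6 (E)-1-benzyloxy-3-(2-benzyloxyethyl)buta-1,3-diene (used as the E/Z mixture)
Conditions: 5 (5 equiv), second-generation Grubbs catalyst (H2IMes)(PCy3)Cl2Ru=CHPh (5 mol %), benzene, 80 °C
Reagents that add atoms: none
Why: enol ether–alkyne cross enyne metathesis, in which the ruthenium alkoxycarbene adds to the terminal alkyne and gives the 1,3-disubstituted diene regioselectively; an E/Z mixture is expected, of which only the E isomer can reach the s-cis form needed in step 4.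

Step 4
Reactants: 2 2-methoxy-6-methyl-1,4-benzoquinone; 6 (E)-1-benzyloxy-3-(2-benzyloxyethyl)buta-1,3-diene
Product: 7 racemic endo cycloadduct (cis-fused 2-methoxy-1,6-diene-3,10-dione; 4β-Me; 9β-H; 5α-OBn)
Conditions: toluene, 60 °C
Reagents that add atoms: none
Why: normal-demand Diels–Alder reaction at the methyl-bearing quinone double bond (the methoxy-bearing one is a deactivated vinylogous ester); the nucleophilic diene terminus C8 bonds to the quinone CH (C9) β to the more electron-poor C3 carbonyl, so the benzyloxy carbon C5 lies next to quaternary C4, suprafacial addition gives the cis fusion and the endo transition state places 5-OBn trans to the C4 methyl.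

Step 5
Reactants: 7 racemic endo cycloadduct
Product: 9 racemic cis-fused 1,6-diene-3,10-dione (methoxy group removed), via methoxy dione 8 (not isolated)
Conditions: Zn, AcOH, THF, 0 °C to rt; filter, aq. NaHCO3 wash; then DBU (0.2 equiv), CH2Cl2, 0 °C
Reagents that add atoms: none
Why: Zn/AcOH conjugate reduction of the enedione C1=C2 bond gives β-methoxy ketone 8, from which DBU removes methanol by E1cB elimination (C1–H α to the C10 ketone) to give the unsubstituted enedione; C4 and C5 are untouched and any epimerisation at C9 is immaterial because C9 is enolised in step 6.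

Step 6
Reactants: 9 racemic cis-fused 1,6-diene-3,10-dione
Product: 11 racemic 9β-hydroxy-1,6-diene-3,10-dione, via potassium enolate 10 (not isolated)
Conditions: KN(SiMe3)2, THF, −78 °C; then 2-(phenylsulfonyl)-3-phenyloxaziridine, −78 °C; AcOH quench
Reagents that add atoms: 2-(phenylsulfonyl)-3-phenyloxaziridine, O=S(=O)(c1ccccc1)N1OC1c1ccccc1
Why: C9–H is the only enolisable hydrogen, so a single enolate forms and is hydroxylated by the N-sulfonyloxaziridine (enolate oxidation); the oxidant should enter on the β face, because the pseudo-axial 5α-benzyloxy group is 1,3-related to C9 and shields the α face more than the vicinal C4 methyl shields the β face, which restores the cis ring fusion.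

Step 7
Reactants: 11 racemic 9β-hydroxy-1,6-diene-3,10-dione
Product: 12 racemic 9β-hydroxy-6-ene-3,10-dione
Conditions: Zn, AcOH, THF, 0 °C to rt
Reagents that add atoms: none
Why: Zn/AcOH conjugate reduction of the enedione double bond, which leaves the tertiary α-ketol, the isolated C6=C7 alkene and the benzyl ethers untouched and creates no stereocentre.

Step 8
Reactants: 12 racemic 9β-hydroxy-6-ene-3,10-dione
Product: 13 racemic 9β,10β-dihydroxy-4β,10α-dimethyl-6-en-3-one
Conditions: MeMgBr (3 equiv), CH2Cl2/Et2O, −78 °C; aq. NH4Cl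
Reagents that add atoms: methylmagnesium bromide, C[Mg]Br
Why: chelation-controlled Grignard addition, in which the C9 magnesium alkoxide chelates and activates the adjacent C10 carbonyl over the neopentyl C3 ketone, and in the chelated chair of ring A the methyl enters equatorially, anti to the syn-axial C4 methyl, so the new hydroxyl is axial (β) and cis to the C9 hydroxyl.

Step 9
Reactants: 13 racemic 9β,10β-dihydroxy-4β,10α-dimethyl-6-en-3-one
Product: 14 racemic 3α,9β,10β-triol
Conditions: K[sec-Bu3BH] (4 equiv), THF, −78 °C; aq. NH4Cl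
Reagents that add atoms: none
Why: bulky trialkylborohydride reduction of a hindered cyclohexanone, in which hydride approaches C3 equatorially because the axial trajectory is blocked by the syn-axial C8 methylene of ring B, giving the axial 3α-alcohol trans to the C4 methyl.

Step 10
Reactants: 14 racemic 3α,9β,10β-triol
Product: 15 (3S)-3α,9β,10β-triol (single enantiomer)
Conditions: Burkholderia cepacia lipase (Amano PS), vinyl acetate, t-BuOMe, 35 °C, stopped near half conversion; chromatography
Reagents that add atoms: none
Why: lipase-catalysed kinetic resolution by irreversible transesterification, in which the (3R)-enantiomer should be acetylated and the (3S)-alcohol left behind and separated, fixing the absolute configuration of all five stereocentres present.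

Step 11
Reactants: 15 (3S)-3α,9β,10β-triol
Product: 16 3-O-TBS ether (9β,10β-diol)
Conditions: TBSOTf (1.1 equiv), 2,6-lutidine, CH2Cl2, −78 °C
Reagents that add atoms: tert-butyldimethylsilyl triflate, CC(C)(C)[Si](C)(C)OS(=O)(=O)C(F)(F)F
Why: silyl ether formation, in which the secondary C3 hydroxyl reacts far faster than the two tertiary hydroxyls at low temperature.

Step 12
Reactants: 16 3-O-TBS ether (9β,10β-diol)
Product: 18 6β,9β,10β-triol with the C7 side chain α, via alkylborane 17 (not isolated)
Conditions: BH3·THF (excess), THF, 0 °C to rt; then NaOH, H2O2, 0 °C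
Reagents that add atoms: hydrogen peroxide, OO
Why: hydroboration–oxidation, in which boron adds to the less substituted C6 and hydrogen to C7, both on the convex β face (anti to ring A and to the allylic 5α-benzyloxy group), and oxidation with retention gives the 6β-alcohol with 5,6-trans and 6,7-trans relationships.

Step 13
Reactants: 18 6β,9β,10β-triol with the C7 side chain α
Product: 19 5α,6β,9β,10β,12-pentaol
Conditions: H2 (1 atm), Pd(OH)2/C, EtOAc/EtOH, rt
Reagents that add atoms: none
Why: hydrogenolysis of both benzyl ethers, to which the silyl ether, the tertiary alcohols and the saturated skeleton are inert.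

Step 14
Reactants: 19 5α,6β,9β,10β,12-pentaol
Product: 21 trans-fused 12,6-lactone (5α,9β,10β-triol), via lactol 20 (not isolated)
Conditions: TEMPO (10 mol %), KBr (10 mol %), NaOCl (2.2 equiv), NaHCO3, CH2Cl2/H2O, 0 °C
Reagents that add atoms: none
Why: TEMPO-mediated oxidative lactonisation of a 1,4-diol, in which the primary alcohol is oxidised selectively to the aldehyde, trapped by the 6β-hydroxyl as the five-membered lactol and oxidised on to the γ-lactone; the hindered C5 and the tertiary hydroxyls should not react and no stereocentre changes.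

Step 15
Reactants: 21 trans-fused 12,6-lactone (5α,9β,10β-triol)
Product: 22 5α-mesylate (cis-decalin hydroxy mesylate)
Conditions: Ms2O, pyridine, DMAP (cat.), CH2Cl2, 0 °C to rt
Reagents that add atoms: methanesulfonic anhydride, CS(=O)(=O)OS(C)(=O)=O
Why: sulfonylation of the only secondary hydroxyl with retention at C5; without a trialkylamine no sulfene forms, so the tertiary hydroxyls stay free, and pyridine is too weak a base to start the fragmentation.

Step 16
Reactants: 22 5α-mesylate (cis-decalin hydroxy mesylate)
Product: 24 (4Z)-10-hydroxy-9-oxo-3-(TBS-oxy)germacr-4-en-12,6-olide, via potassium alkoxide 23 (not isolated)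
Conditions: KOtBu (1.05 equiv), THF, 0 °C, 15 min; aq. NH4Cl
Reagents that add atoms: none
Why: KOtBu deprotonates the tertiary C9 hydroxyl, and in alkoxide 23 the oxygen lone pair pushes into the C4–C9 bond, which is anti-periplanar to the equatorial C5–O bond of the mesylate, so C4–C9 breaks while C9=O and C4=C5 form and mesylate leaves in one concerted heterolysis. The closest known reaction type is the Grob (Wharton) fragmentation of decalin 1,3-diol monosulfonates to cyclodecenones. No ring is closed end to end: the ten-membered ring is uncovered when the bond shared by rings A and B is cleaved, and the γ-lactone is carried through unchanged. No new stereocentre is formed; the alkene geometry is stereospecific, because in the cis-fused decalin C3 is axial and the C4 methyl equatorial on ring B, so C3 and C6 are gauche across C4–C5 and end up cis on the double bond (Z). The step needs fragmentation to outrun lactone enolisation, elimination or substitution at C5, and base-induced shift of the product α-ketol; the trans-fused lactone locks ring B in the chair with equatorial C5, C6 and C7 substituents (no anti-periplanar hydrogen for E2, C4 quaternary), O–H deprotonation is faster than C–H deprotonation, and one equivalent of base is used at 0 °C with a prompt quench.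

Step 17
Reactants: 24 (4Z)-10-hydroxy-9-oxo-3-(TBS-oxy)germacr-4-en-12,6-olide
Product: 25 10-O-triethylsilyl ether of the keto lactone
Conditions: TESOTf, 2,6-lutidine, CH2Cl2, −78 to 0 °C
Reagents that add atoms: triethylsilyl triflate, CC[Si](CC)(CC)OS(=O)(=O)C(F)(F)F
Why: silylation of the tertiary α-hydroxyl with a silyl triflate, under which 2,6-lutidine should not enolise the ketone or the lactone.

Step 18
Reactants: 25 10-O-triethylsilyl ether of the keto lactone
Product: 26 (9S)-9-hydroxy lactone (3-OTBS; 10-OTES)
Conditions: K[sec-Bu3BH], THF, −78 °C; aq. NH4Cl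
Reagents that add atoms: none
Why: non-chelating bulky hydride reduction of an α-silyloxy ketone (Cornforth-type dipole control), in which the C10–OSiEt3 bond is opposed to the C9=O dipole and hydride enters from the ring periphery, so the new hydroxyl should come out trans on the ring to the C10 oxygen (9S); the γ-lactone is not reduced at −78 °C.

Step 19
Reactants: 26 (9S)-9-hydroxy lactone (3-OTBS; 10-OTES)
Product: 30 α-methylene lactone with free 9-hydroxyl, via dilithium enolate 27 (not isolated), via Mannich base 28 (not isolated), via ammonium iodide 29 (not isolated)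
Conditions: LiN(iPr)2 (2.3 equiv), THF, −78 °C; CH2=NMe2 I, −78 °C to rt; then MeI, MeOH, rt; then NaHCO3, CH2Cl2/H2O
Reagents that add atoms: dimethylmethyleneiminium iodide (Eschenmoser's salt), C=[N+](C)C.[I-]
Why: lactone α-methylenation by Mannich reaction of the enolate, N-quaternisation and E1cB loss of trimethylamine; the C9 hydroxyl is carried as its lithium alkoxide (an O-aminomethyl adduct would hydrolyse on work-up) and the transient C11 stereocentre is destroyed.

Step 20
Reactants: 30 α-methylene lactone with free 9-hydroxyl; 31 angelic acid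
Product: 33 9-O-angeloyl bis-silyl ether, via mixed anhydride 32 (not isolated)
Conditions: 31, 2,4,6-trichlorobenzoyl chloride, Et3N, toluene, rt; then 30, 75 °C
Reagents that add atoms: none
Why: Yamaguchi esterification through the mixed anhydride of angelic acid, an acylation that should keep the Z geometry of the acyl group; the C9 hydroxyl is the only free hydroxyl and its configuration is retained.

Step 21
Reactants: 33 9-O-angeloyl bis-silyl ether
Product: 34 CNP0549192.1 (target)
Conditions: HF·pyridine, pyridine, THF, 0 °C to rt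
Reagents that add atoms: none
Why: fluoride-mediated cleavage of the secondary TBS and tertiary TES ethers under buffered conditions that should leave the angelate, the α-methylene lactone and the allylic alcohol intact.

**Compound list**
1 | 2-methoxy-6-methylphenol | COc1cccc(C)c1O | starting material
2 | 2-methoxy-6-methyl-1,4-benzoquinone | COC1=CC(=O)C=C(C)C1=O | intermediate
3 | but-3-yn-1-ol | C#CCCO | starting material
4 | benzyl but-3-yn-1-yl ether | C#CCCOCc1ccccc1 | intermediate
5 | benzyl vinyl ether | C=COCc1ccccc1 | starting material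
6 | (E)-1-benzyloxy-3-(2-benzyloxyethyl)buta-1,3-diene | C=C(CCOCc1ccccc1)/C=C/OCc1ccccc1 | intermediate
7 | racemic endo cycloadduct: 5α-benzyloxy-7-(2-benzyloxyethyl)-2-methoxy-4β-methyl-9β-H-cis-decalin-1,6-diene-3,10-dione | C[C@@]12[C@H](OCc3ccccc3)C=C(CCOCc3ccccc3)C[C@@H]1C(=O)C=C(OC)C2=O | intermediate
8 | racemic 2-methoxy-6-ene-3,10-dione (C2 epimers) | C[C@@]12[C@H](OCc3ccccc3)C=C(CCOCc3ccccc3)C[C@@H]1C(=O)CC(OC)C2=O | intermediate (not isolated)
9 | racemic 5α-benzyloxy-7-(2-benzyloxyethyl)-4β-methyl-9β-H-cis-decalin-1,6-diene-3,10-dione | C[C@@]12[C@H](OCc3ccccc3)C=C(CCOCc3ccccc3)C[C@@H]1C(=O)C=CC2=O | intermediate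
10 | potassium 9(10)-enolate of 9 | C[C@@]12[C@H](OCc3ccccc3)C=C(CCOCc3ccccc3)CC1=C([O-])C=CC2=O.[K+] | intermediate (not isolated)
11 | racemic 9β-hydroxy-1,6-diene-3,10-dione | C[C@@]12[C@H](OCc3ccccc3)C=C(CCOCc3ccccc3)C[C@]1(O)C(=O)C=CC2=O | intermediate
12 | racemic 9β-hydroxy-6-ene-3,10-dione | C[C@@]12[C@H](OCc3ccccc3)C=C(CCOCc3ccccc3)C[C@]1(O)C(=O)CCC2=O | intermediate
13 | racemic 9β,10β-dihydroxy-4β,10α-dimethyl-6-en-3-one | C[C@@]12[C@H](OCc3ccccc3)C=C(CCOCc3ccccc3)C[C@]1(O)[C@@](C)(O)CCC2=O | intermediate
14 | racemic 5α-benzyloxy-7-(2-benzyloxyethyl)-4β,10α-dimethyl-cis-decal-6-ene-3α,9β,10β-triol | C[C@@]12[C@H](OCc3ccccc3)C=C(CCOCc3ccccc3)C[C@]1(O)[C@@](C)(O)CC[C@@H]2O | intermediate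
15 | (3S)-enantiomer of triol 14 | C[C@@]12[C@H](OCc3ccccc3)C=C(CCOCc3ccccc3)C[C@]1(O)[C@@](C)(O)CC[C@@H]2O | intermediate
16 | 3α-O-TBS ether of 15 | C[C@@]12[C@H](OCc3ccccc3)C=C(CCOCc3ccccc3)C[C@]1(O)[C@@](C)(O)CC[C@@H]2O[Si](C)(C)C(C)(C)C | intermediate
17 | 6β-boryl adduct of 16 (drawn as the monoalkylborane) | C[C@@]12[C@H](OCc3ccccc3)[C@@H](B)[C@H](CCOCc3ccccc3)C[C@]1(O)[C@@](C)(O)CC[C@@H]2O[Si](C)(C)C(C)(C)C | intermediate (not isolated)
18 | 5α-benzyloxy-7α-(2-benzyloxyethyl)-3α-(TBS-oxy)-4β,10α-dimethyl-cis-decalin-6β,9β,10β-triol | C[C@@]12[C@H](OCc3ccccc3)[C@@H](O)[C@H](CCOCc3ccccc3)C[C@]1(O)[C@@](C)(O)CC[C@@H]2O[Si](C)(C)C(C)(C)C | intermediate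
19 | 7α-(2-hydroxyethyl)-3α-(TBS-oxy)-4β,10α-dimethyl-cis-decalin-5α,6β,9β,10β-tetraol (pentaol) | C[C@@]12[C@H](O)[C@@H](O)[C@H](CCO)C[C@]1(O)[C@@](C)(O)CC[C@@H]2O[Si](C)(C)C(C)(C)C | intermediate
20 | 12,6-lactol (anomers) | C[C@@]12[C@H](O)[C@H]3OC(O)C[C@@H]3C[C@]1(O)[C@@](C)(O)CC[C@@H]2O[Si](C)(C)C(C)(C)C | intermediate (not isolated)
21 | trans-fused 12,6-lactone; 5α,9β,10β-triol; 3α-OTBS | C[C@@]12[C@H](O)[C@H]3OC(=O)C[C@@H]3C[C@]1(O)[C@@](C)(O)CC[C@@H]2O[Si](C)(C)C(C)(C)C | intermediate
22 | 5α-mesylate of 21 (fragmentation precursor) | C[C@@]12[C@H](OS(C)(=O)=O)[C@H]3OC(=O)C[C@@H]3C[C@]1(O)[C@@](C)(O)CC[C@@H]2O[Si](C)(C)C(C)(C)C | intermediate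
23 | potassium 9-alkoxide of 22 | C[C@@]12[C@H](OS(C)(=O)=O)[C@H]3OC(=O)C[C@@H]3C[C@]1([O-])[C@@](C)(O)CC[C@@H]2O[Si](C)(C)C(C)(C)C.[K+] | intermediate (not isolated)
24 | (4Z)-10-hydroxy-9-oxo-3-(TBS-oxy)germacr-4-en-12,6-olide (C3, C6, C7, C10 as in the target) | O=C1C[C@H]2CC(=O)O[C@@H]2/C=C(/C)[C@@H](O[Si](C)(C)C(C)(C)C)CC[C@]1(C)O | intermediate
25 | 10-O-triethylsilyl ether of 24 | O=C1C[C@H]2CC(=O)O[C@@H]2/C=C(/C)[C@@H](O[Si](C)(C)C(C)(C)C)CC[C@]1(C)O[Si](CC)(CC)CC | intermediate
26 | (9S)-9-hydroxy-3-(TBS-oxy)-10-(TES-oxy)germacr-4Z-en-12,6-olide | O[C@H]1C[C@H]2CC(=O)O[C@@H]2/C=C(/C)[C@@H](O[Si](C)(C)C(C)(C)C)CC[C@]1(C)O[Si](CC)(CC)CC | intermediate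
27 | dilithium 9-alkoxide lactone enolate of 26 | [O-][C@H]1C[C@H]2C=C([O-])O[C@@H]2/C=C(/C)[C@@H](O[Si](C)(C)C(C)(C)C)CC[C@]1(C)O[Si](CC)(CC)CC.[Li+].[Li+] | intermediate (not isolated)
28 | 11-(dimethylaminomethyl) lactone (C11 epimers) | CN(C)CC1C(=O)O[C@@H]2/C=C(/C)[C@@H](O[Si](C)(C)C(C)(C)C)CC[C@](C)(O[Si](CC)(CC)CC)[C@@H](O)C[C@@H]12 | intermediate (not isolated)
29 | 11-(trimethylammoniomethyl) lactone iodide | C[N+](C)(C)CC1C(=O)O[C@@H]2/C=C(/C)[C@@H](O[Si](C)(C)C(C)(C)C)CC[C@](C)(O[Si](CC)(CC)CC)[C@@H](O)C[C@@H]12.[I-] | intermediate (not isolated)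
30 | (9S)-9-hydroxy-3-(TBS-oxy)-10-(TES-oxy)germacra-4Z,11(13)-dien-12,6-olide | C=C1C(=O)O[C@@H]2/C=C(/C)[C@@H](O[Si](C)(C)C(C)(C)C)CC[C@](C)(O[Si](CC)(CC)CC)[C@@H](O)C[C@@H]12 | intermediate
31 | angelic acid | C/C=C(/C)C(=O)O | starting material
32 | angelic 2,4,6-trichlorobenzoic anhydride | C/C=C(/C)C(=O)OC(=O)c1c(Cl)cc(Cl)cc1Cl | intermediate (not isolated)
33 | 9-O-angeloyl-3-O-TBS-10-O-TES derivative | C=C1C(=O)O[C@@H]2/C=C(/C)[C@@H](O[Si](C)(C)C(C)(C)C)CC[C@](C)(O[Si](CC)(CC)CC)[C@@H](OC(=O)/C(C)=C\C)C[C@@H]12 | intermediate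
34 | CNP0549192.1: (3S,6R,7S,9S,10S,4Z)-9-angeloyloxy-3,10-dihydroxygermacra-4,11(13)-dien-12,6-olide | C=C1C(=O)O[C@@H]2/C=C(/C)[C@@H](O)CC[C@](C)(O)[C@@H](OC(=O)/C(C)=C\C)C[C@@H]12 | target

**Totals**
Total step count: 21.
Longest linear sequence: 20 steps (3 to 34, steps 2 to 21); the quinone branch (step 1) joins at step 4.

**Steps most likely to fail**

Step 10. The lipase may not accept the hindered axial C3 alcohol, or may discriminate the enantiomers poorly, so the resolution could stall or give low enantiomeric purity. Fallback (classical resolution): set out from racemic triol 14 and acylate the C3 hydroxyl with (1S)-camphanic chloride (pyridine, DMAP, CH2Cl2). The two diastereomeric esters are separated by chromatography or crystallisation. The ester of the (3S) series, camphanate ester F1, is cleaved with K2CO3 in MeOH, and the route is rejoined at 15.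

Step 18. Hydride may be delivered to the wrong face of the ten-membered ring ketone, through a conformer in which the C10–O bond is not opposed to the carbonyl, which would erode the C9 configuration. Fallback (internal hydride delivery): set out from hydroxy ketone 24, before silylation. Reduction with Me4NBH(OAc)3 in MeCN/AcOH at −20 °C binds boron to the C10 oxygen and delivers hydride to C9 on the side of the C10–O bond, which should give the same 9S configuration by a different control element, as the 9,10-diol F2. Exhaustive silylation (TESOTf, 2,6-lutidine) gives the bis(triethylsilyl) ether F3. PPTS in MeOH at 0 °C should remove the less hindered secondary silyl ether, and the route is rejoined at 26.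

Step 20. The angeloyl unit may isomerise to the E (tigloyl) isomer during activation, or acylation of the hindered C9 hydroxyl next to the silylated C10 centre may be too slow. Fallback (build the Z ester on the oxygen): set out from 30 and acylate with 2-[bis(2,2,2-trifluoroethoxy)phosphoryl]propanoic acid and DCC; acyl transfer through the phosphono ketene tolerates hindered alcohols and gives the phosphonopropanoate ester F4. Still–Gennari olefination (KN(SiMe3)2, 18-crown-6, THF, −78 °C, acetaldehyde) then forms the Z-2-methylbut-2-enoate, and the route is rejoined at 33.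

**Further compounds**
F1 | step 10 | (1S)-camphanate ester of (3S)-triol 15 | C[C@@]12[C@H](OCc3ccccc3)C=C(CCOCc3ccccc3)C[C@]1(O)[C@@](C)(O)CC[C@@H]2OC(=O)[C@@]45CC[C@@](C)(C(=O)O4)C5(C)C
F2 | step 18 | (9S)-9,10-dihydroxy-3-(TBS-oxy)germacr-4Z-en-12,6-olide | O[C@H]1C[C@H]2CC(=O)O[C@@H]2/C=C(/C)[C@@H](O[Si](C)(C)C(C)(C)C)CC[C@]1(C)O
F3 | step 18 | 9,10-bis(triethylsilyl) ether of F2 | CC[Si](CC)(CC)O[C@H]1C[C@H]2CC(=O)O[C@@H]2/C=C(/C)[C@@H](O[Si](C)(C)C(C)(C)C)CC[C@]1(C)O[Si](CC)(CC)CC
F4 | step 20 | 9-O-{2-[bis(2,2,2-trifluoroethoxy)phosphoryl]propanoyl} derivative of 30 | C=C1C(=O)O[C@@H]2/C=C(/C)[C@@H](O[Si](C)(C)C(C)(C)C)CC[C@](C)(O[Si](CC)(CC)CC)[C@@H](OC(=O)C(C)P(=O)(OCC(F)(F)F)OCC(F)(F)F)C[C@@H]12
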